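**Retrosynthetic overview**

Locants follow bicyclo[8.4.0]tetradecane numbering of the target (C1/C10 ring fusion, C2–C9 in the ten-membered ring, C11–C14 in the cyclohexane ring).
Target ⇒ C7–C8 (Ni/Cr addition of a 2-iodoenoate to the C8 aldehyde; ten-membered ring, closed last) ⇒ C2=C3 (HWE on a lactol that masks the C2 aldehyde as a temporary ring) ⇒ cyclohexane core + iodoalkenyl phosphonate.
Cyclohexane core ⇒ C12–C13 and C11–C10 in one radical [4+2] annulation of an acyclic iodoalkyl enoate with 2-borylallyl acetate (allene 1,2-synthon; loss of boron and acetate unveils C11=CH2); this ring is closed first.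
Enabling feature: in the cyclohexane ring C11 carries the exocyclic CH2 next to the ring CH2 C12 (a 2-substituted allyl unit), C13 is a bare CH2 that can hold a primary radical, and C10 lies β to the oxygenated C8, so that C10=C9–C8(=O)OEt is a built-in radical acceptor.
Acyclic precursor ⇒ 3-methylbutanal + ethyl 5-nitropenta-2,4-dienoate (amine-catalysed Michael addition sets C14 and C1, which relay to C10 in the annulation; C8 is set by a chiral chromium complex).

Key step: step 6

Assumption: the (S)-oxazoline–sulfonamide ligand of step 14 is taken to direct addition to the Si face of the C8 aldehyde (8R); if the sense is the reverse, the (R)-ligand is used instead.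

**Route**

Step 1
Reactants: 1 ethyl (E)-4-oxobut-2-enoate; 2 nitromethane
Product: 4 ethyl (2E,4E)-5-nitropenta-2,4-dienoate, via nitroaldol adduct 3 (not isolated)
Conditions: MeNO2 (5 equiv), Et3N (0.1 equiv), THF, 0 °C; then MsCl, Et3N, CH2Cl2, −20 to 0 °C
Reagents that add atoms: none
Why: A Henry (nitroaldol) addition to the aldehyde, which is far more electrophilic than the enoate terminus, followed by mesylation and E1cB elimination should give the conjugated (E,E)-nitrodiene as the thermodynamically favoured isomer.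

Step 2
Reactants: 4 ethyl (2E,4E)-5-nitropenta-2,4-dienoate; 5 3-methylbutanal (2 equiv)
Product: 7 ethyl (2E,4S,5S)-5-(hydroxymethyl)-6-methyl-4-(nitromethyl)hept-2-enoate, via nitro aldehyde 6 (not isolated)
Conditions: (R)-2-[diphenyl(trimethylsilyloxy)methyl]pyrrolidine (10 mol %), PhCO2H (10 mol %), toluene, 0 °C; then NaBH4, EtOH, −20 °C, AcOH quench
Reagents that add atoms: none
Why: Enamine catalysis (diarylprolinol silyl ether Michael addition of an aldehyde to a nitroalkene) should deliver the 1,4-adduct at the nitro-activated terminus C1 through the usual synclinal open transition state, the (R)-catalyst shielding one enamine face so that the syn pair C14(S)/C1(S) is set by the catalyst, and the in situ borohydride reduction removes the epimerisable aldehyde before isolation.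

Step 3
Reactants: 7 ethyl (2E,4S,5S)-5-(hydroxymethyl)-6-methyl-4-(nitromethyl)hept-2-enoate
Product: 8 ethyl (2E,4S,5S)-5-(iodomethyl)-6-methyl-4-(nitromethyl)hept-2-enoate
Conditions: I2, PPh3, imidazole, CH2Cl2, 0 °C
Reagents that add atoms: iodine, II
Why: Appel-type iodination converts the primary alcohol into the iodide under near-neutral conditions that leave the nitro group, the enoate and both stereocentres untouched.

Step 4
Reactants: 9 2-bromoprop-2-en-1-ol
Product: 10 2-(4,4,5,5-tetramethyl-1,3,2-dioxaborolan-2-yl)prop-2-en-1-ol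
Conditions: B2pin2, Pd(dppf)Cl2 (3 mol %), KOAc, 1,4-dioxane, 80 °C
Reagents that add atoms: bis(pinacolato)diboron, CC1(C)OB(OC1(C)C)B1OC(C)(C)C(C)(C)O1
Why: Miyaura borylation of a 1,1-disubstituted alkenyl bromide by zerovalent palladium tolerates the free allylic hydroxyl and gives the alkenyl pinacol boronate.

Step 5
Reactants: 10 2-(4,4,5,5-tetramethyl-1,3,2-dioxaborolan-2-yl)prop-2-en-1-ol
Product: 11 2-(4,4,5,5-tetramethyl-1,3,2-dioxaborolan-2-yl)prop-2-en-1-yl acetate
Conditions: Ac2O, pyridine, 4-(dimethylamino)pyridine (cat.), CH2Cl2, 0 °C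
Reagents that add atoms: acetic anhydride, CC(=O)OC(C)=O
Why: Standard nucleophile-catalysed acylation of the primary allylic alcohol installs the acetate that later serves as the leaving group β to boron.

Step 6
Reactants: 8 ethyl (2E,4S,5S)-5-(iodomethyl)-6-methyl-4-(nitromethyl)hept-2-enoate; 11 2-(4,4,5,5-tetramethyl-1,3,2-dioxaborolan-2-yl)prop-2-en-1-yl acetate
Product: 13 ethyl 2-[(1S,2R,3S)-6-methylidene-2-(nitromethyl)-3-(propan-2-yl)cyclohexyl]acetate, via acetoxy boronate 12 (not isolated)
Conditions: 11 (5 equiv), Bu3SnH (1.3 equiv, syringe pump), AIBN (cat.), PhH, 80 °C, 0.02 M; then TBAF–AcOH, THF, 0 °C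
Reagents that add atoms: none
Why: Proposed new method: a tin-mediated radical [4+2] annulation in which 11 serves as an allene 1,2-synthon: iodine abstraction from 8 gives the primary C13 radical, which adds to the CH2 terminus of the alkenylboronate (C12–C13 bond), the tertiary α-boryl radical at C11 then closes onto C10 of the enoate (C11–C10 bond), the ester-stabilised C9 radical is reduced by Bu3SnH, and fluoride finally triggers elimination of boron and acetate from 12, which can only give the C11=CH2 alkene. The closest known reaction types are the stannane-mediated addition of alkyl radicals to alkenylboronates, the exo cyclisation of α-boryl radicals onto alkenes and the Peterson-type elimination of β-acyloxy boronates; their merger in one chain on an iodoalkyl enoate is not precedented. The cyclohexane is the only ring closed and it closes in the 6-exo-trig mode, while 4-exo or 5-endo attack of the C13 radical on its own enoate is too slow to compete with intermolecular addition to excess 11. C10 is the only lasting new stereocentre and is set by substrate control from C1 and C14: in the chair-like transition state C1–H eclipses the (E)-enoate (least allylic strain) and the alternative with axial C9 suffers a syn-diaxial clash with the C14 isopropyl group, so the C9 arm should end trans to the nitromethyl arm, whereas the C11 centre of 12 is erased by the elimination. The step needs chemoselectivity for C–I over the primary nitro group and for addition and cyclisation over premature reduction or 1,5-hydrogen transfer from C1–H, which is secured by the very fast iodine abstraction, the inertness of primary C–NO2 bonds to stannyl radicals, the excess of 11, slow addition of Bu3SnH, the activated enoate acceptor and the fact that acetoxy cannot leave as a radical, so that cyclisation and not allyl transfer follows.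

Step 7
Reactants: 13 ethyl 2-[(1S,2R,3S)-6-methylidene-2-(nitromethyl)-3-(propan-2-yl)cyclohexyl]acetate
Product: 14 2-[(1S,2R,3S)-6-methylidene-2-(nitromethyl)-3-(propan-2-yl)cyclohexyl]ethan-1-ol
Conditions: LiBH4, THF, 0 °C to rt
Reagents that add atoms: none
Why: Borohydride reduction of the ethyl ester to the primary alcohol is chemoselective, since aliphatic nitro groups and isolated alkenes are inert to LiBH4.

Step 8
Reactants: 14 2-[(1S,2R,3S)-6-methylidene-2-(nitromethyl)-3-(propan-2-yl)cyclohexyl]ethan-1-ol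
Product: 17 (4aS,8S,8aR)-5-methylidene-8-(propan-2-yl)-3,4,4a,5,6,7,8,8a-octahydro-1H-isochromen-1-ol (both anomers), via sodium nitronate 15 (not isolated), via hydroxy aldehyde 16 (not isolated)
Conditions: NaOMe, MeOH, 0 °C; then aq. TiCl3, NH4OAc (pH 5–6), rt
Reagents that add atoms: water, O
Why: Reductive Nef reaction: the nitronate is reduced by TiCl3 to the imine, which hydrolyses at pH 5–6 to the aldehyde without epimerising the adjacent C1, and the aldehyde is trapped at once by the C8 hydroxyl as the trans-fused six-membered lactol.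

Step 9
Reactants: 18 trimethyl phosphonoacetate (2 equiv); 19 2-(2-bromoethyl)-1,3-dioxolane
Product: 20 methyl 2-(dimethoxyphosphoryl)-4-(1,3-dioxolan-2-yl)butanoate
Conditions: NaH, DMSO, 50 °C
Reagents that add atoms: none
Why: SN2 C-alkylation of the sodium phosphonoacetate with a primary bromide, run with excess phosphonate to limit dialkylation.

Step 10
Reactants: 20 methyl 2-(dimethoxyphosphoryl)-4-(1,3-dioxolan-2-yl)butanoate
Product: 21 methyl 2-(dimethoxyphosphoryl)-5-oxopentanoate
Conditions: 1 M HCl, acetone, rt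
Reagents that add atoms: water, O
Why: Acid-catalysed acetal hydrolysis liberates the aldehyde, the phosphonoacetate being stable to dilute acid.

Step 11
Reactants: 21 methyl 2-(dimethoxyphosphoryl)-5-oxopentanoate; 22 tert-butyl (triphenylphosphoranylidene)acetate
Product: 24 7-tert-butyl 1-methyl (5Z)-2-(dimethoxyphosphoryl)-6-iodohept-5-enedioate, via iodo ylide 23 (not isolated)
Conditions: 22, NIS, CH2Cl2, −20 °C; then 21, 0 °C to rt
Reagents that add atoms: N-iodosuccinimide, O=C1CCC(=O)N1I
Why: Wittig reaction of the α-iodo stabilised ylide, made in situ by iodination of the ylide, should give the (Z)-2-iodoenoate (ester trans to the chain), as is usual for α-halo stabilised ylides.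

Step 12
Reactants: 17 (4aS,8S,8aR)-5-methylidene-8-(propan-2-yl)-3,4,4a,5,6,7,8,8a-octahydro-1H-isochromen-1-ol; 24 7-tert-butyl 1-methyl (5Z)-2-(dimethoxyphosphoryl)-6-iodohept-5-enedioate
Product: 25 7-tert-butyl 1-methyl (2E,5Z)-2-{[(1S,2S,6S)-2-(2-hydroxyethyl)-3-methylidene-6-(propan-2-yl)cyclohexyl]methylidene}-6-iodohept-5-enedioate
Conditions: LiCl, DBU, MeCN, 0 °C to rt
Reagents that add atoms: none
Why: Horner–Wadsworth–Emmons olefination (LiCl/amidine variant) of the open hydroxy-aldehyde form of the lactol with the α-substituted phosphonoacetate should give the (E)-trisubstituted enoate (ester trans to the ring), the α-branched aldehyde reinforcing the E preference, and it frees the C8 hydroxyl.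

Step 13
Reactants: 25 7-tert-butyl 1-methyl (2E,5Z)-2-{[(1S,2S,6S)-2-(2-hydroxyethyl)-3-methylidene-6-(propan-2-yl)cyclohexyl]methylidene}-6-iodohept-5-enedioate
Product: 26 7-tert-butyl 1-methyl (2E,5Z)-6-iodo-2-{[(1S,2S,6S)-3-methylidene-2-(2-oxoethyl)-6-(propan-2-yl)cyclohexyl]methylidene}hept-5-enedioate
Conditions: 1,1,1-triacetoxy-1,1-dihydro-1,2-benziodoxol-3(1H)-one (DMP), CH2Cl2, 0 °C to rt
Reagents that add atoms: none
Why: Dess–Martin oxidation turns the primary alcohol into the aldehyde under neutral conditions compatible with the alkenyl iodide and both enoates.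

Step 14
Reactants: 26 7-tert-butyl 1-methyl (2E,5Z)-6-iodo-2-{[(1S,2S,6S)-3-methylidene-2-(2-oxoethyl)-6-(propan-2-yl)cyclohexyl]methylidene}hept-5-enedioate
Product: 27 tert-butyl (1S,2E,6E,8R,10S,14S)-8-hydroxy-3-(methoxycarbonyl)-11-methylidene-14-(propan-2-yl)bicyclo[8.4.0]tetradeca-2,6-diene-7-carboxylate
Conditions: CrCl2 (4 equiv), (S)-N-[2-(4-isopropyl-4,5-dihydro-1,3-oxazol-2-yl)-6-methylphenyl]methanesulfonamide (4.4 equiv), Et3N, NiCl2 (cat.), THF, rt, 1 mM (syringe pump)
Reagents that add atoms: none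
Why: Intramolecular Nozaki–Hiyama–Kishi reaction: zerovalent nickel inserts into the C7–I bond, transmetalation gives the alkenylchromium species, which adds to the C8 aldehyde at high dilution with retention of the alkene geometry (C5 and C8 cis, as the ring demands), and the new C8 stereocentre is set by the chiral chromium–sulfonamide complex (reagent control, Si-face addition giving 8R).

Step 15
Reactants: 27 tert-butyl (1S,2E,6E,8R,10S,14S)-8-hydroxy-3-(methoxycarbonyl)-11-methylidene-14-(propan-2-yl)bicyclo[8.4.0]tetradeca-2,6-diene-7-carboxylate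
Product: 29 target, via bis-silyl derivative 28 (not isolated)
Conditions: TMSOTf, 2,6-lutidine, CH2Cl2, 0 °C; then aq. citric acid, MeOH
Reagents that add atoms: none
Why: Silyl triflate-mediated cleavage of the tert-butyl ester (loss of 2-methylpropene) under buffered, non-protic conditions spares the methyl ester, the exocyclic alkene and the allylic alcohol, and the transient silyl ester and silyl ether are hydrolysed on mild acidic work-up.

**Compound list**

1 | ethyl (E)-4-oxobut-2-enoate | CCOC(=O)/C=C/C=O | starting material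
2 | nitromethane | C[N+](=O)[O-] | starting material
3 | ethyl (E)-4-hydroxy-5-nitropent-2-enoate (racemic) | CCOC(=O)/C=C/C(O)C[N+](=O)[O-] | intermediate
4 | ethyl (2E,4E)-5-nitropenta-2,4-dienoate | CCOC(=O)/C=C/C=C/[N+](=O)[O-] | intermediate
5 | 3-methylbutanal | CC(C)CC=O | starting material
6 | ethyl (2E,4S,5S)-5-formyl-6-methyl-4-(nitromethyl)hept-2-enoate | O=C[C@@H](C(C)C)[C@@H](C[N+](=O)[O-])/C=C/C(=O)OCC | intermediate
7 | ethyl (2E,4S,5S)-5-(hydroxymethyl)-6-methyl-4-(nitromethyl)hept-2-enoate | OC[C@@H](C(C)C)[C@@H](C[N+](=O)[O-])/C=C/C(=O)OCC | intermediate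
8 | ethyl (2E,4S,5S)-5-(iodomethyl)-6-methyl-4-(nitromethyl)hept-2-enoate | IC[C@@H](C(C)C)[C@@H](C[N+](=O)[O-])/C=C/C(=O)OCC | intermediate
9 | 2-bromoprop-2-en-1-ol | OCC(Br)=C | starting material
10 | 2-(4,4,5,5-tetramethyl-1,3,2-dioxaborolan-2-yl)prop-2-en-1-ol | OCC(=C)B1OC(C)(C)C(C)(C)O1 | intermediate
11 | 2-(4,4,5,5-tetramethyl-1,3,2-dioxaborolan-2-yl)prop-2-en-1-yl acetate | CC(=O)OCC(=C)B1OC(C)(C)C(C)(C)O1 | intermediate
12 | ethyl 2-[(1S,2R,3S)-6-(acetoxymethyl)-2-(nitromethyl)-3-(propan-2-yl)-6-(4,4,5,5-tetramethyl-1,3,2-dioxaborolan-2-yl)cyclohexyl]acetate (both C6 epimers) | CC(=O)OCC1(B2OC(C)(C)C(C)(C)O2)CC[C@@H](C(C)C)[C@@H](C[N+](=O)[O-])[C@@H]1CC(=O)OCC | intermediate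
13 | ethyl 2-[(1S,2R,3S)-6-methylidene-2-(nitromethyl)-3-(propan-2-yl)cyclohexyl]acetate | C=C1CC[C@@H](C(C)C)[C@@H](C[N+](=O)[O-])[C@@H]1CC(=O)OCC | intermediate
14 | 2-[(1S,2R,3S)-6-methylidene-2-(nitromethyl)-3-(propan-2-yl)cyclohexyl]ethan-1-ol | C=C1CC[C@@H](C(C)C)[C@@H](C[N+](=O)[O-])[C@@H]1CCO | intermediate
15 | sodium nitronate of 14 (C=N(O−)O− Na+ in place of CH2NO2) | C=C1CC[C@@H](C(C)C)[C@@H](C=[N+]([O-])[O-])[C@@H]1CCO.[Na+] | intermediate
16 | (1R,2S,6S)-2-(2-hydroxyethyl)-3-methylidene-6-(propan-2-yl)cyclohexane-1-carbaldehyde | C=C1CC[C@@H](C(C)C)[C@@H](C=O)[C@@H]1CCO | intermediate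
17 | (4aS,8S,8aR)-5-methylidene-8-(propan-2-yl)-3,4,4a,5,6,7,8,8a-octahydro-1H-isochromen-1-ol (both anomers) | C=C1CC[C@@H](C(C)C)[C@H]2C(O)OCC[C@H]12 | intermediate
18 | trimethyl phosphonoacetate | COC(=O)CP(=O)(OC)OC | starting material
19 | 2-(2-bromoethyl)-1,3-dioxolane | BrCCC1OCCO1 | starting material
20 | methyl 2-(dimethoxyphosphoryl)-4-(1,3-dioxolan-2-yl)butanoate (racemic) | COC(=O)C(CCC1OCCO1)P(=O)(OC)OC | intermediate
21 | methyl 2-(dimethoxyphosphoryl)-5-oxopentanoate (racemic) | COC(=O)C(CCC=O)P(=O)(OC)OC | intermediate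
22 | tert-butyl (triphenylphosphoranylidene)acetate | CC(C)(C)OC(=O)C=P(c1ccccc1)(c1ccccc1)c1ccccc1 | starting material
23 | tert-butyl 2-iodo-2-(triphenylphosphoranylidene)acetate | CC(C)(C)OC(=O)C(I)=P(c1ccccc1)(c1ccccc1)c1ccccc1 | intermediate
24 | 7-tert-butyl 1-methyl (5Z)-2-(dimethoxyphosphoryl)-6-iodohept-5-enedioate (racemic at C2) | COC(=O)C(CC/C=C(\I)C(=O)OC(C)(C)C)P(=O)(OC)OC | intermediate
25 | 7-tert-butyl 1-methyl (2E,5Z)-2-{[(1S,2S,6S)-2-(2-hydroxyethyl)-3-methylidene-6-(propan-2-yl)cyclohexyl]methylidene}-6-iodohept-5-enedioate | C=C1CC[C@@H](C(C)C)[C@@H](/C=C(/C(=O)OC)CC/C=C(\I)C(=O)OC(C)(C)C)[C@@H]1CCO | intermediate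
26 | 7-tert-butyl 1-methyl (2E,5Z)-6-iodo-2-{[(1S,2S,6S)-3-methylidene-2-(2-oxoethyl)-6-(propan-2-yl)cyclohexyl]methylidene}hept-5-enedioate | C=C1CC[C@@H](C(C)C)[C@@H](/C=C(/C(=O)OC)CC/C=C(\I)C(=O)OC(C)(C)C)[C@@H]1CC=O | intermediate
27 | tert-butyl (1S,2E,6E,8R,10S,14S)-8-hydroxy-3-(methoxycarbonyl)-11-methylidene-14-(propan-2-yl)bicyclo[8.4.0]tetradeca-2,6-diene-7-carboxylate | C=C1CC[C@@H](C(C)C)[C@H]2/C=C(/C(=O)OC)CC/C=C(/C(=O)OC(C)(C)C)[C@H](O)C[C@H]12 | intermediate
28 | trimethylsilyl (1S,2E,6E,8R,10S,14S)-3-(methoxycarbonyl)-11-methylidene-14-(propan-2-yl)-8-[(trimethylsilyl)oxy]bicyclo[8.4.0]tetradeca-2,6-diene-7-carboxylate | C=C1CC[C@@H](C(C)C)[C@H]2/C=C(/C(=O)OC)CC/C=C(/C(=O)O[Si](C)(C)C)[C@H](O[Si](C)(C)C)C[C@H]12 | intermediate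
29 | (1S,2E,6E,8R,10S,14S)-8-hydroxy-3-(methoxycarbonyl)-11-methylidene-14-(propan-2-yl)bicyclo[8.4.0]tetradeca-2,6-diene-7-carboxylic acid | C=C1CC[C@@H](C(C)C)[C@H]2/C=C(/C(=O)OC)CC/C=C(/C(=O)O)[C@H](O)C[C@H]12 | target

**Step count and risks**

Total steps: 15. Longest linear sequence: 10 steps (1, 2, 3, 6, 7, 8, 12, 13, 14, 15).

Step 6 (proposed method). What may go wrong: hydrogen transfer from the stannane to the C13 or C11 radical before the C–C bonds form, a 1,5-hydrogen shift from C1–H to the hindered C11 radical, slow closure at the congested C11/C10 pair, and retardation of the chain by reversible stannyl-radical addition to the nitro group. The fallback uses known chemistry, sets out from 8 and rejoins the route at 13. A tin-free radical allyl transfer with ethyl 2-bromoallyl sulfone (dilauroyl peroxide, chlorobenzene, reflux) should give the bromoalkene ethyl (2E,4S,5S)-8-bromo-4-(nitromethyl)-5-(propan-2-yl)nona-2,8-dienoate F1. In a separate operation Bu3SnH/AIBN (benzene, 80 °C, slow addition) generates the small, fast alkenyl radical at C11, which closes 6-exo-trig onto the enoate to give 13.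

Step 14. What may go wrong: poor facial selectivity of the addition to the C8 aldehyde under ligand control in a medium-ring closure, and intermolecular coupling in place of ring closure. The fallback sets out from 26 and rejoins at 27. Ring closure with achiral CrCl2/NiCl2 in DMSO at high dilution gives 27 together with its C8 epimer tert-butyl (1S,2E,6E,8S,10S,14S)-8-hydroxy-3-(methoxycarbonyl)-11-methylidene-14-(propan-2-yl)bicyclo[8.4.0]tetradeca-2,6-diene-7-carboxylate F2. Dess–Martin oxidation of the mixture converges on the enone tert-butyl (1S,2E,6E,10S,14S)-3-(methoxycarbonyl)-11-methylidene-8-oxo-14-(propan-2-yl)bicyclo[8.4.0]tetradeca-2,6-diene-7-carboxylate F3. Oxazaborolidine-catalysed borane reduction ((S)-1-methyl-3,3-diphenyl-tetrahydro-1H,3H-pyrrolo[1,2-c][1,3,2]oxazaborole, BH3·SMe2, −30 °C), with the alkenyl group as the large substituent, should then return the 8R alcohol 27.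

Step 12. What may go wrong: slow opening of the hindered lactol, epimerisation at C1 through the open aldehyde under base, and conjugate addition of the freed C8 alkoxide to the new enoate. The fallback sets out from 14 and rejoins at 25. Silylation (TBSCl, imidazole, DMF) gives tert-butyldimethyl{2-[(1S,2R,3S)-6-methylidene-2-(nitromethyl)-3-(propan-2-yl)cyclohexyl]ethoxy}silane F4. The reductive Nef reaction of step 8 then gives the open aldehyde (1R,2S,6S)-2-{2-[(tert-butyldimethylsilyl)oxy]ethyl}-3-methylidene-6-(propan-2-yl)cyclohexane-1-carbaldehyde F5. Its HWE reaction with 24 gives 7-tert-butyl 1-methyl (2E,5Z)-2-{[(1S,2S,6S)-2-{2-[(tert-butyldimethylsilyl)oxy]ethyl}-3-methylidene-6-(propan-2-yl)cyclohexyl]methylidene}-6-iodohept-5-enedioate F6, and HF·pyridine (THF, 0 °C) removes the silyl group to give 25.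

Further compounds
F1 | step 6 | ethyl (2E,4S,5S)-8-bromo-4-(nitromethyl)-5-(propan-2-yl)nona-2,8-dienoate | C=C(Br)CC[C@@H](C(C)C)[C@@H](C[N+](=O)[O-])/C=C/C(=O)OCC
F2 | step 14 | tert-butyl (1S,2E,6E,8S,10S,14S)-8-hydroxy-3-(methoxycarbonyl)-11-methylidene-14-(propan-2-yl)bicyclo[8.4.0]tetradeca-2,6-diene-7-carboxylate | C=C1CC[C@@H](C(C)C)[C@H]2/C=C(/C(=O)OC)CC/C=C(/C(=O)OC(C)(C)C)[C@@H](O)C[C@H]12
F3 | step 14 | tert-butyl (1S,2E,6E,10S,14S)-3-(methoxycarbonyl)-11-methylidene-8-oxo-14-(propan-2-yl)bicyclo[8.4.0]tetradeca-2,6-diene-7-carboxylate | C=C1CC[C@@H](C(C)C)[C@H]2/C=C(/C(=O)OC)CC/C=C(/C(=O)OC(C)(C)C)C(=O)C[C@H]12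
F4 | step 12 | tert-butyldimethyl{2-[(1S,2R,3S)-6-methylidene-2-(nitromethyl)-3-(propan-2-yl)cyclohexyl]ethoxy}silane | C=C1CC[C@@H](C(C)C)[C@@H](C[N+](=O)[O-])[C@@H]1CCO[Si](C)(C)C(C)(C)C
F5 | step 12 | (1R,2S,6S)-2-{2-[(tert-butyldimethylsilyl)oxy]ethyl}-3-methylidene-6-(propan-2-yl)cyclohexane-1-carbaldehyde | C=C1CC[C@@H](C(C)C)[C@@H](C=O)[C@@H]1CCO[Si](C)(C)C(C)(C)C
F6 | step 12 | 7-tert-butyl 1-methyl (2E,5Z)-2-{[(1S,2S,6S)-2-{2-[(tert-butyldimethylsilyl)oxy]ethyl}-3-methylidene-6-(propan-2-yl)cyclohexyl]methylidene}-6-iodohept-5-enedioate | C=C1CC[C@@H](C(C)C)[C@@H](/C=C(/C(=O)OC)CC/C=C(\I)C(=O)OC(C)(C)C)[C@@H]1CCO[Si](C)(C)C(C)(C)C
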